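The hexamer is cut at the C–CH2 bond between the central rings C and D. The methylene carbon sits on ring D ortho to two hydroxyls, so ring D can be unveiled as an ortho-quinone methide from a dimethylaminomethyl (Mannich) trimer D–E–F; the ring C carbon is the only unsubstituted, doubly hydroxyl-flanked position of trimer A–B–C. One thermal operation expels dimethylamine and joins the two unprotected trimers by conjugate addition and rearomatisation. Both trimers derive from one symmetrical dimer, 3,3'-methylenebis(butyrylphloroglucinol): as a bis-nucleophile it takes up the ring A Mannich base, and as its bis-Mannich base it is desymmetrised by the ring F monomer.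

Key step: step 9

Remark: the target has no stereocentre and no stereogenic double bond; ring A (the gem-dimethyl butyrylfilicinic acid ring) is written as the enol tautomer of the target SMILES, rings B to E are the four butyrylphloroglucinol rings in chain order, ring F is the terminal methylated ring, and Mannich bases are written as neutral amines although they should exist as inner salts.

Step 1
Reactants: 1 phloroglucinol (benzene-1,3,5-triol); 2 butyryl chloride
Product: 3 butyrylphloroglucinol (1-(2,4,6-trihydroxyphenyl)butan-1-one)
Conditions: AlCl3 (4 equiv), CH2Cl2/MeNO2, 0 °C to 40 °C; then ice/1 M HCl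
Reagents that add atoms: butyryl chloride CCCC(=O)Cl
Why: Friedel–Crafts acylation of the threefold activated ring, in which the first acyl group, held as its AlCl3 chelate, deactivates the ring so that the reaction should stop at the monoketone.

Step 2
Reactants: 4 2-methylphloroglucinol (2-methylbenzene-1,3,5-triol); 2 butyryl chloride
Product: 5 ring F monomer (1-(2,4,6-trihydroxy-3-methylphenyl)butan-1-one)
Conditions: AlCl3 (4 equiv), CH2Cl2/MeNO2, 0 °C to 40 °C; then ice/1 M HCl
Reagents that add atoms: butyryl chloride CCCC(=O)Cl
Why: Friedel–Crafts acylation as in step 1, where the two open ring positions of 4 are equivalent, so only one regioisomer can form.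

Step 3
Reactants: 3 butyrylphloroglucinol; 6 iodomethane
Product: 7 butyrylfilicinic acid (ring A monomer; 2-butanoyl-3,5-dihydroxy-4,4-dimethylcyclohexa-2,5-dien-1-one), via monomethyl ketone 5 (not isolated)
Conditions: NaOMe (3.5 equiv), MeI (2.5 equiv), MeOH, 0 °C to rt
Reagents that add atoms: iodomethane CI
Why: Dearomatising double C-methylation of the phenolate (enolate alkylation, the usual preparation of acylfilicinic acids), in which the first methyl group gives 5 and the second should enter preferentially at the same, now most electron-rich carbon, locking the ring as the gem-dimethyl enol-trione; other methylation products are removed by crystallisation or chromatography.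

Step 4
Reactants: 3 butyrylphloroglucinol (4 equiv); 8 formaldehyde
Product: 11 3,3'-methylenebis(butyrylphloroglucinol) dimer (a CH2 group joining two 3-butanoyl-2,4,6-trihydroxyphenyl rings; one free ring carbon on each ring), via hydroxymethyl ketone 9 (not isolated), via ortho-quinone methide 10 (not isolated)
Conditions: 37% aq. HCHO (1 equiv), KOH (aq., 1%), 0 °C to rt, 15 min; then 1 M HCl
Reagents that add atoms: formaldehyde C=O
Why: Lederer–Manasse hydroxymethylation of the phenolate, loss of hydroxide to the ortho-quinone methide and Michael addition of a second phenolate (classical methylene-bis formation), with the fourfold excess of 3 holding the condensation at the dimer and the surplus monomer being recovered.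

Step 5
Reactants: 7 butyrylfilicinic acid; 12 bis(dimethylamino)methane
Product: 13 ring A Mannich base (2-butanoyl-6-[(dimethylamino)methyl]-3,5-dihydroxy-4,4-dimethylcyclohexa-2,5-dien-1-one)
Conditions: CH2(NMe2)2 (1.5 equiv), MeCN, 0 °C, slow addition of 7 to the aminal
Reagents that add atoms: bis(dimethylamino)methane CN(C)CN(C)C
Why: Mannich aminomethylation, in which the strongly acidic enol ionises the aminal to the methyleneiminium ion that is captured at the only unsubstituted ring carbon, while inverse addition and precipitation of the inner salt should keep a second molecule of 7 from adding.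

Step 6
Reactants: 13 ring A Mannich base; 11 dimer (3 equiv)
Product: 15 trimer A–B–C (butyrylfilicinic acid ring–CH2–butyrylphloroglucinol ring–CH2–butyrylphloroglucinol ring with one free carbon on ring C), via ring A methylidene trione 14 (not isolated)
Conditions: 1,4-dioxane, 80 °C, Ar sweep
Reagents that add atoms: none
Why: Thermal loss of dimethylamine from the inner salt gives the alkylidene trione 14, a strong Michael acceptor that is trapped by one of the two equivalent free ring carbons of 11 and rearomatises (Mannich-base quinone methide alkylation), with the threefold excess of 11 suppressing the second alkylation.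

Step 7
Reactants: 11 dimer; 12 bis(dimethylamino)methane
Product: 17 bis-Mannich base of the dimer (a dimethylaminomethyl group on the remaining ring carbon of each ring), via mono-Mannich dimer 16 (not isolated)
Conditions: CH2(NMe2)2 (3 equiv), MeCN, 0 °C to rt
Reagents that add atoms: bis(dimethylamino)methane CN(C)CN(C)C
Why: Twofold Mannich aminomethylation at the two hydroxyl-flanked aromatic C–H positions, driven to completion by excess aminal to a product that has no free ring carbon left and therefore cannot condense with itself.

Step 8
Reactants: 17 bis-Mannich base (3 equiv); 5 ring F monomer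
Product: 19 trimer D–E–F Mannich base (ring F–CH2–ring E–CH2–ring D carrying CH2NMe2 on its last ring carbon), via ortho-quinone methide 18 (not isolated)
Conditions: 1,4-dioxane/MeCN, 60 °C, sealed tube; reversed-phase separation (aq. HCO2H/MeCN)
Reagents that add atoms: none
Why: Reversible loss of dimethylamine from one arm of 17 gives ortho-quinone methide 18, which is trapped irreversibly by the single free ring carbon of 5 (Mannich-base quinone methide alkylation), while the excess of the bis-electrophile and the retained amine should keep the second arm intact, so the symmetrical dimer is desymmetrised in one operation.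

Step 9
Reactants: 15 trimer A–B–C (1.1 equiv); 19 trimer D–E–F Mannich base
Product: 21 target hexamer A–B–C–D–E–F, via ring D ortho-quinone methide 20 (not isolated)
Conditions: 1,4-dioxane, 70 °C, Ar sweep
Reagents that add atoms: none
Why: On heating, the zwitterionic Mannich base 19 loses dimethylamine by an E1cB-type elimination and unveils ring D as the ortho-quinone methide 20, whose exocyclic methylene is the carbon that becomes the central bridge. The only unsubstituted ring carbon of 15, the ring C position ortho to two hydroxyls and para to the third, adds to this methylene in a conjugate (vinylogous Michael) fashion, and tautomerisation restores both aromatic rings and forms the ring C–CH2 bond. The closest known reaction type is the Mannich-base (ortho-quinone methide) alkylation of phloroglucinols used for unsymmetrical methylene-bridged acylphloroglucinol dimers. No ring is closed and no stereocentre is formed. The step needs cross-coupling without homo-coupling and C- over O-alkylation: 19 has no free ring carbon and 15 has no leaving group, so neither can react with itself, while O-adducts and additions at substituted carbons cannot aromatise and should revert to 20. The acidic ring A enol of 15 binds the released amine, which together with the moderate temperature and the argon sweep should limit base-induced exchange of the existing methylene bridges.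

Compound list
1 | phloroglucinol (benzene-1,3,5-triol) | Oc1cc(O)cc(O)c1 | starting material
2 | butyryl chloride | CCCC(=O)Cl | starting material
3 | butyrylphloroglucinol, 1-(2,4,6-trihydroxyphenyl)butan-1-one | CCCC(=O)c1c(O)cc(O)cc1O | intermediate
4 | 2-methylphloroglucinol (2-methylbenzene-1,3,5-triol) | Cc1c(O)cc(O)cc1O | starting material
5 | ring F monomer, 1-(2,4,6-trihydroxy-3-methylphenyl)butan-1-one | CCCC(=O)c1c(O)cc(O)c(C)c1O | intermediate
6 | iodomethane | CI | starting material
7 | butyrylfilicinic acid, 2-butanoyl-3,5-dihydroxy-4,4-dimethylcyclohexa-2,5-dien-1-one | CCCC(=O)C1=C(O)C(C)(C)C(O)=CC1=O | intermediate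
8 | formaldehyde | C=O | starting material
9 | 1-[2,4,6-trihydroxy-3-(hydroxymethyl)phenyl]butan-1-one | CCCC(=O)c1c(O)cc(O)c(CO)c1O | intermediate
10 | ortho-quinone methide of 9, 2-butanoyl-3,5-dihydroxy-6-methylidenecyclohexa-2,4-dien-1-one | CCCC(=O)C1=C(O)C=C(O)C(=C)C1=O | intermediate
11 | 3,3'-methylenebis(butyrylphloroglucinol), CH2 joining two 3-butanoyl-2,4,6-trihydroxyphenyl rings | CCCC(=O)c1c(O)cc(O)c(Cc2c(O)cc(O)c(C(=O)CCC)c2O)c1O | intermediate
12 | bis(dimethylamino)methane (N,N,N',N'-tetramethylmethanediamine) | CN(C)CN(C)C | starting material
13 | ring A Mannich base, 2-butanoyl-6-[(dimethylamino)methyl]-3,5-dihydroxy-4,4-dimethylcyclohexa-2,5-dien-1-one | CCCC(=O)C1=C(O)C(C)(C)C(O)=C(CN(C)C)C1=O | intermediate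
14 | ring A methylidene trione, 2-butanoyl-3-hydroxy-4,4-dimethyl-6-methylidenecyclohex-2-ene-1,5-dione | CCCC(=O)C1=C(O)C(C)(C)C(=O)C(=C)C1=O | intermediate
15 | trimer A–B–C with one free carbon on ring C | CCCC(=O)C1=C(O)C(C)(C)C(O)=C(Cc2c(O)c(Cc3c(O)cc(O)c(C(=O)CCC)c3O)c(O)c(C(=O)CCC)c2O)C1=O | intermediate
16 | mono-Mannich base of dimer 11 (one ring carries CH2NMe2, the other a free ring carbon) | CCCC(=O)c1c(O)cc(O)c(Cc2c(O)c(CN(C)C)c(O)c(C(=O)CCC)c2O)c1O | intermediate
17 | bis-Mannich base of dimer 11 (CH2NMe2 on the last ring carbon of each ring) | CCCC(=O)c1c(O)c(CN(C)C)c(O)c(Cc2c(O)c(CN(C)C)c(O)c(C(=O)CCC)c2O)c1O | intermediate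
18 | ortho-quinone methide formed from one arm of 17 | CCCC(=O)c1c(O)c(CN(C)C)c(O)c(CC2=C(O)C(C(=O)CCC)=C(O)C(=C)C2=O)c1O | intermediate
19 | trimer D–E–F Mannich base (CH2NMe2 on ring D, methyl on ring F) | CCCC(=O)c1c(O)c(C)c(O)c(Cc2c(O)c(Cc3c(O)c(CN(C)C)c(O)c(C(=O)CCC)c3O)c(O)c(C(=O)CCC)c2O)c1O | intermediate
20 | ring D ortho-quinone methide of trimer D–E–F | CCCC(=O)c1c(O)c(C)c(O)c(Cc2c(O)c(CC3=C(O)C(C(=O)CCC)=C(O)C(=C)C3=O)c(O)c(C(=O)CCC)c2O)c1O | intermediate
21 | target hexamer A–B–C–D–E–F (no stereocentre) | CCCC(=O)C1=C(O)C(C)(C)C(O)=C(Cc2c(O)c(Cc3c(O)c(Cc4c(O)c(Cc5c(O)c(Cc6c(O)c(C)c(O)c(C(=O)CCC)c6O)c(O)c(C(=O)CCC)c5O)c(O)c(C(=O)CCC)c4O)c(O)c(C(=O)CCC)c3O)c(O)c(C(=O)CCC)c2O)C1=O | target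

Total step count: 9. Longest linear sequence: 5 steps (steps 1, 4, 7, 8, 9 from 1 through 3, 11, 17 and 19 to 21; the branch through 7, 13 and 15 is equally long).

Steps most likely to fail

Step 9 (key step). Under heat and in the presence of the released amine, the existing methylene bridges may open by retro-Michael cleavage and recombine at random. The ring A–CH2–ring B link is the most exposed, because its filicinic enolate is a good leaving group. The hexamer would then be diluted by shorter and longer oligomers. Release of the quinone methide may also be slow if the amine is held as a salt by ring A. The fallback is an amine-free, acid-catalysed coupling at room temperature. It sets out from 19, which has no filicinic link and should tolerate heat. Reflux in MeOH under a nitrogen stream should exchange the dimethylamino group for methoxide through 20 and give the ring D methoxymethyl trimer F1. F1 and 15 are then joined with catalytic camphorsulfonic acid in MeCN or hexafluoroisopropanol at room temperature, by acid-promoted loss of methanol and Friedel–Crafts benzylation of the ring C carbon. This comes back to the route at 21.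

Step 8. The remaining aminomethyl arm of 19 may react a second time with 5. Unreacted 17 may be lost by self-condensation of its quinone methide if the amine escapes, and the two amphoteric amines may resist separation. The fallback is a stepwise sequence with the electrophile on the monomer and only neutral phenols to separate. It sets out from 5: a Mannich reaction with 12 in MeCN at 0 °C should give the Mannich base of the ring F monomer F2. Heating F2 with 11 (3 equiv) in dioxane passes through the ring F ortho-quinone methide F3 and should give the trimer D–E–F with one free ring D carbon F4. A Mannich reaction of F4 with 12 at 0 °C comes back to the route at 19.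

Step 6. The dimer 11 may be alkylated at both of its free ring carbons, and the newly formed filicinic link may exchange under the reaction conditions. The fallback is linear chain growth with the cheap monomer 3 in large excess. It sets out from 13: heating with 3 (10 equiv) in dioxane should give, through 14, the dimer A–B F5. A Mannich reaction with 12 should give its ring B Mannich base F6. Heating F6 with 3 (10 equiv) passes through the ring B ortho-quinone methide F7 and comes back to the route at 15.

Further compounds
F1 | step 9 | ring D methoxymethyl trimer D–E–F | CCCC(=O)c1c(O)c(C)c(O)c(Cc2c(O)c(Cc3c(O)c(COC)c(O)c(C(=O)CCC)c3O)c(O)c(C(=O)CCC)c2O)c1O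
F2 | step 8 | Mannich base of the ring F monomer, 1-{3-[(dimethylamino)methyl]-2,4,6-trihydroxy-5-methylphenyl}butan-1-one | CCCC(=O)c1c(O)c(CN(C)C)c(O)c(C)c1O
F3 | step 8 | ring F ortho-quinone methide | CCCC(=O)C1=C(O)C(=C)C(=O)C(C)=C1O
F4 | step 8 | trimer D–E–F with one free ring D carbon | CCCC(=O)c1c(O)c(C)c(O)c(Cc2c(O)c(Cc3c(O)cc(O)c(C(=O)CCC)c3O)c(O)c(C(=O)CCC)c2O)c1O
F5 | step 6 | dimer A–B (butyrylfilicinic acid ring–CH2–butyrylphloroglucinol ring) | CCCC(=O)C1=C(O)C(C)(C)C(O)=C(Cc2c(O)cc(O)c(C(=O)CCC)c2O)C1=O
F6 | step 6 | ring B Mannich base of dimer A–B | CCCC(=O)C1=C(O)C(C)(C)C(O)=C(Cc2c(O)c(CN(C)C)c(O)c(C(=O)CCC)c2O)C1=O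
F7 | step 6 | ring B ortho-quinone methide of dimer A–B | CCCC(=O)C1=C(O)C(C)(C)C(O)=C(CC2=C(O)C(C(=O)CCC)=C(O)C(=C)C2=O)C1=O
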